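Compound numbers refer to the compound list that follows the steps.

## Analysis of the target

Target 20 is a 2-arylchroman-3-ol: benzo ring A is fused to dihydropyran ring C (O1, C2, C3, C4, C4a, C8a). C2 carries a 4-hydroxy-3,5-dimethoxyphenyl group (ring B), C3 a hydroxyl, C5 a 2-(3-hydroxyphenyl)ethyl chain and C7 a methoxy group. The only stereocentres are the neighbours C2 (R) and C3 (S), which place the aryl group and the hydroxyl trans on ring C. The C2–O1 bond is a benzylic ether para to an oxygen donor. It ionises under acid and, once the ring-B phenol is free, can open through a quinone methide, so C2 is epimerisable; ring A is an electron-rich resorcinol ether open to electrophiles at C6 and C8. Ring A is 1,2,3,5-tetrasubstituted with two carbon substituents on adjacent carbons (C5, C4a) next to an oxygen (C8a), a pattern that electrophilic substitution of a resorcinol does not deliver. A second difficulty is the fate of the aryl oxygens: the two on ring A must end differently (O1 in the ring, the C7 oxygen methylated), while the phenols of ring B and of the chain must end free. The strategy rests on C5 and C4a being neighbouring ring-A carbons that bear the chain CH2 and C4, with the C8a oxygen beside C4a and the C7 oxygen meta to it. This is the pattern left when a carbon nucleophile and a carbon electrophile add across the triple bond of a 3,5-dioxygenated benzyne. Because C4 is a CH2 group, the electrophile can be a terminal epoxide that already holds C3 in its final configuration.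

## Retrosynthetic reasoning

**20 from 19.** The two O–benzyl bonds on the ring-B oxygen and the chain phenol are cut first. Benzyl has to survive organolithiums, a Lewis acid, protic acid and a basic methylation, and then leave under neutral conditions. The forward hydrogenolysis must spare the benzylic C2–O1 bond.

**19 from 18.** The C7 O–methyl bond is cut next. Late methylation lets ring A travel as a symmetric bis-acetal up to the ring closure. In 18 the C7 oxygen is the only free phenol, so the forward step only has to leave the C3 alcohol alone.

**18 from 16.** Ring C is opened at O1–C2. This is the one ring bond whose carbon end is a stabilised cation equivalent (benzylic, para to an alkoxy group), so acid alone can form it, and the same acid removes the three acetal groups of 16. The cut also assigns the ring-A oxygens their roles: the one ortho to the C4 methylene closes the ring, the other stays free for methylation. The forward step must set C2 relative to C3 through the preference for the 2,3-trans ring, so the benzylic configuration of 16 is of no consequence.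

**16 from 3, 6 and 11.** The two bonds from ring A to carbon, C5–CH2 and C4a–C4, are cut together. They sit on adjacent ring carbons, and cutting both reduces the crowded ring to the mirror-symmetric 3, the chain to the achiral iodide 6 (source of organolithium 13) and the C2–C3–C4 unit to epoxide 11. Cutting C4–C3 or C3–C2 instead would leave the tetrasubstituted ring A to be built separately. In the forward direction 12, made from 3, must release benzyne 14, 13 must add at the future C5, and the resulting 15 must open 11 at its CH2 carbon only.

**11 from 7.** The acetal of 11 goes back to epoxy alcohol 10. The oxirane of 10 goes back to the vinyl group of racemic 9 by a kinetic-resolution epoxidation, which sets the oxirane carbon (future C3) by reagent control. The carbinol–vinyl bond of 9 is cut to aldehyde 8, and the benzyl ether of 8 to 7.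

**6 from 4.** The C–I bond goes back to the primary alcohol 5, and the benzyl ether of 5 to phenol 4. The forward steps need only phenol-over-alcohol selectivity.

**3 from 1.** The acetal groups of 3 go back to diol 2, and 2 to 1 by O-demethylation. Acetals replace the methyl ethers of 1 because they must come off later without touching the ring-B methoxy groups.

## Alternatives that were turned down

**Alternative 1:** Ring C is cut at O1–C2 and C3–C4, giving salicylaldehyde A2 and enal A3.
- Forward key step: a diarylprolinol silyl ether forms an iminium ion with A3, the phenol of A2 adds to its β-carbon (O1–C2), and the enamine closes onto the aryl aldehyde (C3–C4). Loss of water gives chromene carbaldehyde A1.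
- For: it is catalytic and convergent, closes ring C in one step, and sets C2 in the absolute sense by the catalyst.
- Against: A1 carries a formyl carbon on C3 that 20 lacks. C3 must become a carbinol trans to the aryl group, which means decarbonylation (for example with RhCl(PPh3)3) and then hydroboration–oxidation.
- Against: 2-aryl-2H-chromenes with donor aryl groups open reversibly to ortho-quinone methides, so C2 may racemise during those steps.
- Against: the donor aryl group makes A3 a poor acceptor, and the ortho chain of A2 crowds the aldol closure.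
- Against: A2 already contains the full ring-A pattern with differentiated oxygens and needs its own multistep synthesis.
- Comparison: the alternative is stronger on catalyst control of C2. The chosen route offers C3 at the right oxidation level from the start, no carbon to excise, and ring A assembled in the key step itself.

**Alternative 2:** Ring A is cut at C8a–C4a, C5–C6 and C7–C8, giving diyne A5 (an ethynyl ether that already holds C2 and C3) and alkynylboronate A6.
- Forward key step: Cp*RuCl(cod) couples the two alkynes of A5 to a ruthenacycle (C8a–C4a, closing ring C), A6 inserts, and reductive elimination gives chroman A4 with boron on C7.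
- For: both stereocentres are fixed in an open chain before any ring exists, so there is no cation and no C2 epimer question. The oxygen pattern of ring A is unambiguous, since O1 is built in and the C7 oxygen comes from boron. On both points it is stronger than the chosen route.
- Against: A5 needs an ethynyl ether of a secondary, electron-rich benzylic alcohol, and such benzylic alkynyl ethers rearrange readily to ketene-derived products.
- Against: the C2/C3 pair must first be made by a separate asymmetric sequence, and the position of boron (C7 versus C6) rests only on a steric preference.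
- Against: oxidation of the C–B bond, methylation, desilylation and hydrogenolysis still follow, so the linear sequence is clearly longer.
- Comparison: the chosen route gives up some stereochemical security at C2 for a much shorter sequence from a commercial symmetric fluoroarene, with the risk gathered in one step.

**Alternative 3:** Ring A is cut at C4a–C5, giving the open-chain triketo ester A9, which is released from diketo-dioxinone A8.
- Forward key step: heating A8 with methanol gives A9 through an acylketene. With Cs2CO3 the C2 enolate of A9 adds to the C7 ketone, and dehydration gives resorcylate A7.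
- For: the chemistry is well established, and ring A is fully regiodefined.
- For: the two phenols of A7 are differentiated from the start, one being hydrogen-bonded to the ester. This is cleaner than the chosen route, which leaves the differentiation to the ring closure.
- Against: A7 is only ring A with a one-carbon handle. C3, C2, ring B, ring C and both stereocentres still have to be added by ester reduction, chain extension, asymmetric oxidation and ring closure.
- Against: that ring closure would pass through the same benzylic cation, so the C2 question is not avoided, and A8 itself takes several steps.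
- Comparison: the chosen route attaches the chain, C4 and the C3 stereocentre to ring A in one operation and is far shorter.

Key step: step 9

## Route

Step 1
Reactants: 1 1-fluoro-3,5-dimethoxybenzene
Product: 2 5-fluorobenzene-1,3-diol
Conditions: BBr3, CH2Cl2, −78 °C → rt; then H2O
Reagents that add atoms: none
Why: Lewis-acid cleavage of aryl methyl ethers (bromide attacks the methyl group of the boron-complexed ether); the aryl C–F bond is inert to BBr3.

Step 2
Reactants: 2 5-fluorobenzene-1,3-diol
Product: 3 1-fluoro-3,5-bis(methoxymethoxy)benzene
Conditions: NaH, MOMCl, DMF, 0 °C → rt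
Reagents that add atoms: chloromethyl methyl ether, COCCl
Why: Williamson-type O-alkylation of both phenoxides; the acetal groups tolerate organolithiums, activate the neighbouring C–H and come off later under acid.

Step 3
Reactants: 4 2-(3-hydroxyphenyl)ethanol
Product: 5 2-[3-(benzyloxy)phenyl]ethanol
Conditions: BnBr, K2CO3, acetone, reflux
Reagents that add atoms: benzyl bromide, BrCc1ccccc1
Why: Williamson etherification; carbonate deprotonates only the phenol, so the primary alcohol stays free.

Step 4
Reactants: 5 2-[3-(benzyloxy)phenyl]ethanol
Product: 6 1-(benzyloxy)-3-(2-iodoethyl)benzene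
Conditions: PPh3, I2, imidazole, CH2Cl2, 0 °C → rt
Reagents that add atoms: iodine, II
Why: Appel-type iodination; iodide displaces the alkoxyphosphonium group at the primary carbon (SN2) under neutral conditions that leave the benzyl ether alone.

Step 5
Reactants: 7 syringaldehyde (4-hydroxy-3,5-dimethoxybenzaldehyde)
Product: 8 4-(benzyloxy)-3,5-dimethoxybenzaldehyde
Conditions: BnBr, K2CO3, DMF, 60 °C
Reagents that add atoms: benzyl bromide, BrCc1ccccc1
Why: Williamson etherification of the only acidic OH; the aldehyde is unaffected.

Step 6
Reactants: 8 4-(benzyloxy)-3,5-dimethoxybenzaldehyde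
Product: 9 rac-1-[4-(benzyloxy)-3,5-dimethoxyphenyl]prop-2-en-1-ol
Conditions: CH2=CHMgBr, THF, 0 °C; then aq NH4Cl
Reagents that add atoms: vinylmagnesium bromide, C=C[Mg]Br
Why: Grignard 1,2-addition to the aldehyde; the carbinol forms racemic and is resolved in the next step.

Step 7
Reactants: 9 rac-1-[4-(benzyloxy)-3,5-dimethoxyphenyl]prop-2-en-1-ol
Product: 10 (R)-[4-(benzyloxy)-3,5-dimethoxyphenyl][(S)-oxiran-2-yl]methanol
Conditions: Ti(OiPr)4 (0.2 equiv), D-(−)-diisopropyl tartrate (0.25 equiv), t-BuOOH (0.45 equiv), 4 Å MS, CH2Cl2, −20 °C
Reagents that add atoms: tert-butyl hydroperoxide, CC(C)(C)OO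
Why: Sharpless kinetic resolution; with the D-(−)-tartrate the titanium complex should deliver oxygen to the face of the vinyl group that makes the oxirane carbon S (reagent control), and only the (S)-carbinol fits the reactive conformation, so the erythro epoxy alcohol forms and (R)-9 is left. Conversion is held below one half so that the slow enantiomer does not contribute.

Step 8
Reactants: 10 (R)-[4-(benzyloxy)-3,5-dimethoxyphenyl][(S)-oxiran-2-yl]methanol
Product: 11 (S)-2-[(R)-[4-(benzyloxy)-3,5-dimethoxyphenyl](methoxymethoxy)methyl]oxirane
Conditions: MOMCl, iPr2NEt, CH2Cl2, 0 °C → rt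
Reagents that add atoms: chloromethyl methyl ether, COCCl
Why: O-alkylation of the secondary alcohol under mild amine-base conditions; the acetal prevents Payne rearrangement under the basic conditions of step 9 and later serves as the leaving group at the benzylic carbon. No stereocentre is touched.

Step 9
Reactants: 3 1-fluoro-3,5-bis(methoxymethoxy)benzene, 6 1-(benzyloxy)-3-(2-iodoethyl)benzene, 11 (S)-2-[(R)-[4-(benzyloxy)-3,5-dimethoxyphenyl](methoxymethoxy)methyl]oxirane
Product: 16 (1R,2S)-1-[4-(benzyloxy)-3,5-dimethoxyphenyl]-3-(2-{2-[3-(benzyloxy)phenyl]ethyl}-4,6-bis(methoxymethoxy)phenyl)-1-(methoxymethoxy)propan-2-ol, via lithiated fluoroarene 12 (not isolated), via phenethyllithium 13 (not isolated), via dialkoxybenzyne 14 (not isolated), via aryllithium adduct 15 (not isolated)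
Conditions: 3, n-BuLi, THF, −78 °C; add 13 (from 6, t-BuLi (2 equiv), Et2O/pentane, −78 °C), −78 → −30 °C; then 11 (limiting), BF3·OEt2, −78 °C; then H2O
Reagents that add atoms: none
Why: At −78 °C n-BuLi should remove the proton flanked by fluorine and one acetal oxygen (the most acidic C–H, helped by chelation) to give 12, which is stable at that temperature and loses LiF on warming to give benzyne 14. The primary alkyllithium 13 adds to the aryne carbon remote from the neighbouring acetal oxygen, so the carbanion develops beside that oxygen, where induction and O–Li chelation stabilise it; this gives 15 with the chain on the future C5 and lithium on the future C4a. Recooled to −78 °C, 15 opens the BF3-activated terminal epoxide 11 at its CH2 carbon in an SN2 step, forming the C4a–C4 bond. The closest known reaction type is the carbolithiation of 3,5-dialkoxybenzynes generated from 1-halo-3,5-dialkoxybenzenes with electrophilic quench of the 2-lithio adduct, joined to the BF3·OEt2-promoted opening of epoxides by aryllithiums. No ring is closed and no stereocentre is formed: attack at CH2 leaves the oxirane carbon (future C3, S) and the benzylic carbon as they were. The site of metalation is secured by the low temperature, at which the position between the two acetal oxygens reacts slowly, and the mirror symmetry of 3 makes the two fluorine-flanked positions identical. The regiochemistry of the aryne addition is dictated by the alkoxy group next to the triple bond, and the alkyllithium is far more nucleophilic toward the aryne than the aryllithiums present. Because 11 is the limiting component and 15 is in excess, little alkyllithium should remain to consume the epoxide, and the hindered 2,6-disubstituted aryllithium can only reach the terminal carbon.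

Step 10
Reactants: 16 (1R,2S)-1-[4-(benzyloxy)-3,5-dimethoxyphenyl]-3-(2-{2-[3-(benzyloxy)phenyl]ethyl}-4,6-bis(methoxymethoxy)phenyl)-1-(methoxymethoxy)propan-2-ol
Product: 18 (2R,3S)-2-[4-(benzyloxy)-3,5-dimethoxyphenyl]-5-{2-[3-(benzyloxy)phenyl]ethyl}chromane-3,7-diol, via benzylic cation 17 (not isolated)
Conditions: HCl (ca. 1 M), MeOH/THF, 45 °C, high dilution
Reagents that add atoms: none
Why: Acid-mediated acetal cleavage followed by SN1 cycloetherification; the para-alkoxybenzyl cation 17 is captured by the phenol ortho to the C4 methylene in a six-membered closure. C2 is set by the existing C3 centre: the transition state with aryl and hydroxyl both pseudo-equatorial should be favoured, the trans ring is also the more stable, and reversible ionisation lets the cis epimer drain toward it.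

Step 11
Reactants: 18 (2R,3S)-2-[4-(benzyloxy)-3,5-dimethoxyphenyl]-5-{2-[3-(benzyloxy)phenyl]ethyl}chromane-3,7-diol
Product: 19 (2R,3S)-2-[4-(benzyloxy)-3,5-dimethoxyphenyl]-5-{2-[3-(benzyloxy)phenyl]ethyl}-7-methoxychroman-3-ol
Conditions: MeI, K2CO3, acetone, 40 °C
Reagents that add atoms: iodomethane, CI
Why: Williamson O-methylation of the only free phenol; carbonate does not deprotonate the C3 alcohol, and the other phenols are still benzyl ethers.

Step 12
Reactants: 19 (2R,3S)-2-[4-(benzyloxy)-3,5-dimethoxyphenyl]-5-{2-[3-(benzyloxy)phenyl]ethyl}-7-methoxychroman-3-ol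
Product: 20 (2R,3S)-2-(4-hydroxy-3,5-dimethoxyphenyl)-5-[2-(3-hydroxyphenyl)ethyl]-7-methoxychroman-3-ol
Conditions: H2 (1 atm), Pd/C (10 %), EtOAc/MeOH, rt
Reagents that add atoms: none
Why: Catalytic hydrogenolysis of the two aryl benzyl ethers under neutral conditions; the cyclic benzylic C2–O1 bond of flavan-type ethers is cleaved much more slowly and should survive if the reaction is stopped at full debenzylation.

## Compound list

1 | 1-fluoro-3,5-dimethoxybenzene | COc1cc(F)cc(OC)c1 | starting material
2 | 5-fluorobenzene-1,3-diol | Oc1cc(O)cc(F)c1 | intermediate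
3 | 1-fluoro-3,5-bis(methoxymethoxy)benzene | COCOc1cc(F)cc(OCOC)c1 | intermediate
4 | 2-(3-hydroxyphenyl)ethanol | OCCc1cccc(O)c1 | starting material
5 | 2-[3-(benzyloxy)phenyl]ethanol | OCCc1cccc(OCc2ccccc2)c1 | intermediate
6 | 1-(benzyloxy)-3-(2-iodoethyl)benzene | ICCc1cccc(OCc2ccccc2)c1 | intermediate
7 | syringaldehyde (4-hydroxy-3,5-dimethoxybenzaldehyde) | COc1cc(C=O)cc(OC)c1O | starting material
8 | 4-(benzyloxy)-3,5-dimethoxybenzaldehyde | COc1cc(C=O)cc(OC)c1OCc1ccccc1 | intermediate
9 | rac-1-[4-(benzyloxy)-3,5-dimethoxyphenyl]prop-2-en-1-ol | C=CC(O)c1cc(OC)c(OCc2ccccc2)c(OC)c1 | intermediate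
10 | (R)-[4-(benzyloxy)-3,5-dimethoxyphenyl][(S)-oxiran-2-yl]methanol | O[C@H](c1cc(OC)c(OCc2ccccc2)c(OC)c1)[C@@H]1CO1 | intermediate
11 | (S)-2-[(R)-[4-(benzyloxy)-3,5-dimethoxyphenyl](methoxymethoxy)methyl]oxirane | COCO[C@H](c1cc(OC)c(OCc2ccccc2)c(OC)c1)[C@@H]1CO1 | intermediate
12 | [2-fluoro-4,6-bis(methoxymethoxy)phenyl]lithium | [Li]c1c(F)cc(OCOC)cc1OCOC | intermediate
13 | {2-[3-(benzyloxy)phenyl]ethyl}lithium | [Li]CCc1cccc(OCc2ccccc2)c1 | intermediate
14 | 1,2-didehydro-3,5-bis(methoxymethoxy)benzene (3,5-bis(methoxymethoxy)benzyne) | COCOC1=CC(OCOC)=CC#C1 | intermediate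
15 | (2-{2-[3-(benzyloxy)phenyl]ethyl}-4,6-bis(methoxymethoxy)phenyl)lithium | [Li]c1c(CCc2cccc(OCc3ccccc3)c2)cc(OCOC)cc1OCOC | intermediate
16 | (1R,2S)-1-[4-(benzyloxy)-3,5-dimethoxyphenyl]-3-(2-{2-[3-(benzyloxy)phenyl]ethyl}-4,6-bis(methoxymethoxy)phenyl)-1-(methoxymethoxy)propan-2-ol | COCO[C@H](c1cc(OC)c(OCc2ccccc2)c(OC)c1)[C@@H](O)Cc1c(OCOC)cc(OCOC)cc1CCc1cccc(OCc2ccccc2)c1 | intermediate
17 | 1-[4-(benzyloxy)-3,5-dimethoxyphenyl]-3-(2-{2-[3-(benzyloxy)phenyl]ethyl}-4,6-dihydroxyphenyl)-2-hydroxypropan-1-ylium, carbinol carbon arranged as in 16 | COc1cc([CH+][C@@H](O)Cc2c(O)cc(O)cc2CCc2cccc(OCc3ccccc3)c2)cc(OC)c1OCc1ccccc1 | intermediate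
18 | (2R,3S)-2-[4-(benzyloxy)-3,5-dimethoxyphenyl]-5-{2-[3-(benzyloxy)phenyl]ethyl}chromane-3,7-diol | Oc1cc(CCc2cccc(OCc3ccccc3)c2)c2c(c1)O[C@H](c1cc(OC)c(OCc3ccccc3)c(OC)c1)[C@@H](O)C2 | intermediate
19 | (2R,3S)-2-[4-(benzyloxy)-3,5-dimethoxyphenyl]-5-{2-[3-(benzyloxy)phenyl]ethyl}-7-methoxychroman-3-ol | COc1cc(CCc2cccc(OCc3ccccc3)c2)c2c(c1)O[C@H](c1cc(OC)c(OCc3ccccc3)c(OC)c1)[C@@H](O)C2 | intermediate
20 | (2R,3S)-2-(4-hydroxy-3,5-dimethoxyphenyl)-5-[2-(3-hydroxyphenyl)ethyl]-7-methoxychroman-3-ol | COc1cc(CCc2cccc(O)c2)c2c(c1)O[C@H](c1cc(OC)c(O)c(OC)c1)[C@@H](O)C2 | target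

## Step count and least certain steps

Total: 12 steps. Longest linear sequence: 8 steps (7 → 8 → 9 → 10 → 11 → 16 → 18 → 19 → 20, steps 5 to 12).

**Step 9 (key step).**
- What may go wrong: metalation of 3 between the two acetal oxygens instead of beside fluorine gives an aryllithium that cannot eliminate and competes for the aryne and the epoxide.
- What may go wrong: aryllithiums instead of 13 add to the aryne, leading to biaryls.
- What may go wrong: residual alkyllithium consumes 11, and under BF3 the neighbouring acetal oxygen may take part in epoxide opening.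
- Fallback: this sets out from 3 and 6 with the same carbolithiation, but 15 is quenched with iodine and the aryl iodide 1-{2-[3-(benzyloxy)phenyl]ethyl}-2-iodo-3,5-bis(methoxymethoxy)benzene F1 is isolated and purified. Iodine–lithium exchange on F1 (t-BuLi, −78 °C), transmetalation with MgBr2·OEt2 and CuI-catalysed opening of 11 at its CH2 carbon (THF, −30 → 0 °C) then return to the route at 16. This separates ring-A assembly from the use of the valuable epoxide and avoids BF3.

**Step 10.**
- What may go wrong: poor facial selectivity in the capture of the planar cation gives the 2,3-cis epimer.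
- What may go wrong: hydride shift in the β-hydroxy cation gives a ketone, and the cation or formaldehyde equivalents may alkylate ring A intermolecularly.
- Fallback: this sets out from 16. Acylation of the C3 hydroxyl (pivaloyl chloride, pyridine, DMAP) gives (1R,2S)-1-[4-(benzyloxy)-3,5-dimethoxyphenyl]-3-(2-{2-[3-(benzyloxy)phenyl]ethyl}-4,6-bis(methoxymethoxy)phenyl)-1-(methoxymethoxy)propan-2-yl pivalate F2. Under the same acid the ester carbonyl captures the cation as the more stable trans-dioxolanylium ion, which the phenol opens with inversion. This should give (2R,3S)-2-[4-(benzyloxy)-3,5-dimethoxyphenyl]-5-{2-[3-(benzyloxy)phenyl]ethyl}-7-hydroxychroman-3-yl pivalate F3, the bulky ester also disfavouring the cis transition state. Methylation (MeI, K2CO3) gives (2R,3S)-2-[4-(benzyloxy)-3,5-dimethoxyphenyl]-5-{2-[3-(benzyloxy)phenyl]ethyl}-7-methoxychroman-3-yl pivalate F4, and LiAlH4 removes the ester, returning to the route at 19.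

**Step 7.**
- What may go wrong: insufficient rate difference between the enantiomers of 9, or over-conversion, lowers the enantiomeric purity at the future C3.
- What may go wrong: the titanium alkoxide may open the electron-rich benzylic epoxy alcohol during the slow epoxidation of a monosubstituted alkene.
- Fallback: this sets out from 9. Lipase resolution (Candida antarctica lipase B, vinyl acetate) acylates the R enantiomer to (R)-1-[4-(benzyloxy)-3,5-dimethoxyphenyl]prop-2-en-1-yl acetate F6 and leaves (S)-1-[4-(benzyloxy)-3,5-dimethoxyphenyl]prop-2-en-1-ol F5. Enantiopure F5 is then epoxidised to full conversion in the matched sense (Ti(OiPr)4, D-(−)-diisopropyl tartrate, t-BuOOH), returning to the route at 10 without any dependence on conversion control.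

**Step 12.**
- What may go wrong: hydrogenolytic cleavage of the benzylic C2–O1 bond once the para-phenol of ring B is released.
- What may go wrong: slow removal of the benzyl ether crowded between two methoxy groups.
- Fallback: this sets out from 19 and ends at 20. The benzyl ethers are cleaved heterolytically with BCl3 and pentamethylbenzene as cation scavenger (CH2Cl2, −78 °C), which avoids hydrogen and a metal surface. This fallback makes no new compound (F0).

## Further compounds

F1 | step 9 | 1-{2-[3-(benzyloxy)phenyl]ethyl}-2-iodo-3,5-bis(methoxymethoxy)benzene | Ic1c(CCc2cccc(OCc3ccccc3)c2)cc(OCOC)cc1OCOC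
F2 | step 10 | (1R,2S)-1-[4-(benzyloxy)-3,5-dimethoxyphenyl]-3-(2-{2-[3-(benzyloxy)phenyl]ethyl}-4,6-bis(methoxymethoxy)phenyl)-1-(methoxymethoxy)propan-2-yl pivalate | COCO[C@H](c1cc(OC)c(OCc2ccccc2)c(OC)c1)[C@@H](OC(=O)C(C)(C)C)Cc1c(OCOC)cc(OCOC)cc1CCc1cccc(OCc2ccccc2)c1
F3 | step 10 | (2R,3S)-2-[4-(benzyloxy)-3,5-dimethoxyphenyl]-5-{2-[3-(benzyloxy)phenyl]ethyl}-7-hydroxychroman-3-yl pivalate | Oc1cc(CCc2cccc(OCc3ccccc3)c2)c2c(c1)O[C@H](c1cc(OC)c(OCc3ccccc3)c(OC)c1)[C@@H](OC(=O)C(C)(C)C)C2
F4 | step 10 | (2R,3S)-2-[4-(benzyloxy)-3,5-dimethoxyphenyl]-5-{2-[3-(benzyloxy)phenyl]ethyl}-7-methoxychroman-3-yl pivalate | COc1cc(CCc2cccc(OCc3ccccc3)c2)c2c(c1)O[C@H](c1cc(OC)c(OCc3ccccc3)c(OC)c1)[C@@H](OC(=O)C(C)(C)C)C2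
F5 | step 7 | (S)-1-[4-(benzyloxy)-3,5-dimethoxyphenyl]prop-2-en-1-ol | C=C[C@H](O)c1cc(OC)c(OCc2ccccc2)c(OC)c1
F6 | step 7 | (R)-1-[4-(benzyloxy)-3,5-dimethoxyphenyl]prop-2-en-1-yl acetate | C=C[C@@H](OC(C)=O)c1cc(OC)c(OCc2ccccc2)c(OC)c1
F0 | step 12 | none | none
A1 | alternative 1 | (R)-2-[4-(benzyloxy)-3,5-dimethoxyphenyl]-5-{2-[3-(benzyloxy)phenyl]ethyl}-7-methoxy-2H-chromene-3-carbaldehyde | COc1cc(CCc2cccc(OCc3ccccc3)c2)c2c(c1)O[C@H](c1cc(OC)c(OCc3ccccc3)c(OC)c1)C(C=O)=C2
A2 | alternative 1 | 2-{2-[3-(benzyloxy)phenyl]ethyl}-6-hydroxy-4-methoxybenzaldehyde | COc1cc(O)c(C=O)c(CCc2cccc(OCc3ccccc3)c2)c1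
A3 | alternative 1 | (E)-3-[4-(benzyloxy)-3,5-dimethoxyphenyl]prop-2-enal | COc1cc(/C=C/C=O)cc(OC)c1OCc1ccccc1
A4 | alternative 2 | (2R,3S)-2-[4-(benzyloxy)-3,5-dimethoxyphenyl]-5-{2-[3-(benzyloxy)phenyl]ethyl}-3-(tert-butyldimethylsilyloxy)-7-(4,4,5,5-tetramethyl-1,3,2-dioxaborolan-2-yl)chromane | CC1(C)OB(OC1(C)C)c1cc(CCc2cccc(OCc3ccccc3)c2)c2c(c1)O[C@H](c1cc(OC)c(OCc3ccccc3)c(OC)c1)[C@@H](O[Si](C)(C)C(C)(C)C)C2
A5 | alternative 2 | tert-butyl{[(1R,2S)-1-[4-(benzyloxy)-3,5-dimethoxyphenyl]-7-[3-(benzyloxy)phenyl]-1-(ethynyloxy)hept-4-yn-2-yl]oxy}dimethylsilane | C#CO[C@H](c1cc(OC)c(OCc2ccccc2)c(OC)c1)[C@@H](O[Si](C)(C)C(C)(C)C)CC#CCCc1cccc(OCc2ccccc2)c1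
A6 | alternative 2 | 2-ethynyl-4,4,5,5-tetramethyl-1,3,2-dioxaborolane | C#CB1OC(C)(C)C(C)(C)O1
A7 | alternative 3 | methyl 2-{2-[3-(benzyloxy)phenyl]ethyl}-4,6-dihydroxybenzoate | COC(=O)c1c(O)cc(O)cc1CCc1cccc(OCc2ccccc2)c1
A8 | alternative 3 | 6-{6-[3-(benzyloxy)phenyl]-2,4-dioxohexyl}-2,2-dimethyl-4H-1,3-dioxin-4-one | CC1(C)OC(CC(=O)CC(=O)CCc2cccc(OCc3ccccc3)c2)=CC(=O)O1
A9 | alternative 3 | methyl 9-[3-(benzyloxy)phenyl]-3,5,7-trioxononanoate | COC(=O)CC(=O)CC(=O)CC(=O)CCc1cccc(OCc2ccccc2)c1
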